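Halimane numbering is used: ring A = C1–C5, C10; ring B = C5–C10; C4 carries a methyl and the CH2OAc carbon. Everything rests on growing ring A onto a ring B cyclohexanone by a regiospecific Robinson annulation: the C10 enolate adds to an ethyl vinyl ketone equivalent (C1–C10) and the resulting ethyl ketone condenses onto the C5 carbonyl (C4–C5) in one pot. The step exploits C5 being the sp2 ring-fusion carbon next to the C10 methine: the 4,4-disubstituted C5=C6 array is a masked 4-methyl-4-en-3-one, unmasked later by deconjugative alkylation at C4 and Wolff–Kishner reduction. The precursor is a monocyclic silyl enol ether made by CuBr·SMe2-catalysed Grignard addition to (S)-3,4-dimethylcyclohexenone.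

Key step: step 10

Remark on the chemistry: the target is read as (4R,8S,9R,10S,13R) in the numbering above (side chain C11–C15, C15 = carboxyl carbon, C19 = the oxygenated carbon on C4). H-10, the C19 group and the C9 side chain lie on one face (called α); the methyls on C4, C8 and C9 lie on the other (β). Compound 16 is not assumed to be purchasable and is made in step 9.

Step 1
Reactants: 1 propanal; 2 but-3-en-2-one (methyl vinyl ketone)
Product: 3 (2S)-2-methyl-5-oxohexanal
Conditions: (R)-2-[methoxy(diphenyl)methyl]pyrrolidine (5 mol%), ethyl 3,4-dihydroxybenzoate (20 mol%), neat, 4 °C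
Reagents that add atoms: none
Why: Enamine-catalysed Michael addition of an aldehyde to an enone; the diphenyl(methoxy)methyl group of the (R)-catalyst shields one face of the E-enamine, so the new stereocenter (later C8) should form as S.

Step 2
Reactants: 3 (2S)-2-methyl-5-oxohexanal
Product: 4 (4S)-4-methylcyclohex-2-en-1-one
Conditions: LiOH·H2O (cat.), i-PrOH, 0 °C to rt
Reagents that add atoms: none
Why: Intramolecular aldol condensation (6-(enolendo)-exo-trig closure, then E1cB dehydration) of the methyl ketone onto the aldehyde; mild catalytic base is chosen to limit epimerisation of the α-stereocenter before ring closure.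

Step 3
Reactants: 4 (4S)-4-methylcyclohex-2-en-1-one
Product: 5 trimethyl{[(3R,4S)-3,4-dimethylcyclohex-1-en-1-yl]oxy}silane
Conditions: MeMgBr, CuBr·SMe2 (5 mol%), Me3SiCl, HMPA, THF, −78 °C; Et3N quench
Reagents that add atoms: methylmagnesium bromide, C[Mg]Br; chlorotrimethylsilane, C[Si](C)(C)Cl
Why: TMSCl-accelerated copper-catalysed conjugate addition of a Grignard reagent with in situ O-silylation gives the regiodefined silyl enol ether; the methyl should enter mainly anti to the C4 methyl, but this new stereocenter is erased in step 4.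

Step 4
Reactants: 5 trimethyl{[(3R,4S)-3,4-dimethylcyclohex-1-en-1-yl]oxy}silane
Product: 6 (4S)-3,4-dimethylcyclohex-2-en-1-one
Conditions: Pd(OAc)2 (10 mol%), O2 (1 atm), DMSO, rt
Reagents that add atoms: none
Why: Saegusa–Ito oxidation (palladium enolate, β-hydride elimination, reoxidation of zerovalent palladium by O2) places the double bond on the methylated carbon; the C4 stereocenter is untouched.

Step 5
Reactants: 7 (R)-citronellol, (3R)-3,7-dimethyloct-6-en-1-ol
Product: 8 tert-butyl{[(3R)-3,7-dimethyloct-6-en-1-yl]oxy}dimethylsilane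
Conditions: TBSCl, imidazole, DMF, rt
Reagents that add atoms: tert-butyldimethylsilyl chloride, CC(C)(C)[Si](C)(C)Cl
Why: Routine silylation of the primary alcohol; the ether survives organomagnesium, organolithium and alkoxide reagents and is cleaved in the acidic oxidation of step 12.

Step 6
Reactants: 8 tert-butyl{[(3R)-3,7-dimethyloct-6-en-1-yl]oxy}dimethylsilane
Product: 9 (4R)-6-[(tert-butyldimethylsilyl)oxy]-4-methylhexanoic acid
Conditions: KMnO4 (cat.), NaIO4, K2CO3, t-BuOH/H2O, rt; then citric acid to pH 4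
Reagents that add atoms: sodium periodate (terminal oxidant), [Na+].[O-]I(=O)(=O)=O; potassium permanganate (oxygen carrier), [K+].[O-][Mn](=O)(=O)=O
Why: Lemieux–von Rudloff oxidative cleavage of the trisubstituted alkene to the carboxylic acid and acetone under buffered conditions that spare the silyl ether; the stereocenter is remote.

Step 7
Reactants: 9 (4R)-6-[(tert-butyldimethylsilyl)oxy]-4-methylhexanoic acid
Product: 10 tert-butyl{[(3S)-5-iodo-3-methylpentyl]oxy}dimethylsilane
Conditions: PhI(OAc)2, I2, hν (visible), cyclohexane, reflux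
Reagents that add atoms: iodine, [I][I]
Why: Hunsdiecker-type iododecarboxylation through the acyl hypoiodite and a primary alkyl radical; the stereocenter is two carbons from the radical site and is retained (its descriptor changes only through the priority of iodine).

Step 8
Reactants: 10 tert-butyl{[(3S)-5-iodo-3-methylpentyl]oxy}dimethylsilane; 6 (4S)-3,4-dimethylcyclohex-2-en-1-one
Product: 12 tert-butyl{[(3R)-5-{(1R,6S)-1,6-dimethyl-3-[(trimethylsilyl)oxy]cyclohex-2-en-1-yl}-3-methylpentyl]oxy}dimethylsilane, via Grignard reagent 11 (not isolated)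
Conditions: 10, Mg, THF, rt; then 6, CuBr·SMe2 (10 mol%), Me3SiCl, HMPA, THF, −78 °C; Et3N, pentane work-up
Reagents that add atoms: chlorotrimethylsilane, C[Si](C)(C)Cl
Why: Copper-catalysed conjugate addition with TMSCl trapping; the C4 methyl of 6 is pseudoaxial (A(1,2) strain with the C3 methyl) and the alkyl group should enter anti to it, setting the quaternary C9 with the two ring methyls cis, while silylation fixes the enolate toward C10.

Step 9
Reactants: 13 (1-bromoethenyl)trimethylsilane; 14 N-methoxy-N-methylpropanamide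
Product: 16 2-(trimethylsilyl)pent-1-en-3-one, via vinyl Grignard reagent 15 (not isolated)
Conditions: 13, Mg, THF, reflux; then 14, 0 °C; cold aq. HCl quench
Reagents that add atoms: none
Why: Weinreb ketone synthesis: the chelated tetrahedral adduct resists over-addition and releases the α-silyl enone only on cold acidic quench.

Step 10
Reactants: 12 tert-butyl{[(3R)-5-{(1R,6S)-1,6-dimethyl-3-[(trimethylsilyl)oxy]cyclohex-2-en-1-yl}-3-methylpentyl]oxy}dimethylsilane; 16 2-(trimethylsilyl)pent-1-en-3-one
Product: 20 (4aS,5R,6S)-5-{(3R)-5-[(tert-butyldimethylsilyl)oxy]-3-methylpentyl}-1,5,6-trimethyl-4,4a,5,6,7,8-hexahydronaphthalen-2(3H)-one, via lithium enolate 17 (not isolated), via silyl diketone 18 (not isolated), via diketone 19 (not isolated)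
Conditions: 12, MeLi (1.0 equiv), THF, 0 °C to rt; 16, −78 to −30 °C; then NaOMe, MeOH, rt to 60 °C
Reagents that add atoms: none
Why: MeLi cleaves the Si–O bond of 12 without equilibration to give the C10 lithium enolate 17, which adds in Michael fashion to the α-silyl enone 16 (the silyl group stabilises the new enolate and suppresses oligomerisation and proton transfer) and forms C1–C10 in 18; methoxide then removes the C-silyl group to give 19 and drives the intramolecular aldol condensation of C4 onto the C5 carbonyl, forming C4–C5 and the C4=C5 enone. The closest known reaction type is the Robinson annulation of regiospecifically generated enolates with α-silyl vinyl ketones. Ring A closes in the 6-(enolendo)-exo-trig mode, and E1cB dehydration makes the closure irreversible. The only new stereocenter, C10, is under thermodynamic control (epimerisable α to the C5 ketone in 19 and as the γ-carbon of 20) and should settle with H-10 axial and cis to the equatorial C11 chain, so that only the C9 methyl is axial on ring B. The step needs C10- over C6-alkylation, secured by the enolate regiochemistry fixed in step 8, and fused over bridged aldol closure, secured by the reversibility of the ketol stage with the conjugated enone as the sink.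

Step 11
Reactants: 20 (4aS,5R,6S)-5-{(3R)-5-[(tert-butyldimethylsilyl)oxy]-3-methylpentyl}-1,5,6-trimethyl-4,4a,5,6,7,8-hexahydronaphthalen-2(3H)-one
Product: 22 (1R,4aS,5R,6S)-1-[(benzyloxy)methyl]-5-{(3R)-5-[(tert-butyldimethylsilyl)oxy]-3-methylpentyl}-1,5,6-trimethyl-3,4,4a,5,6,7-hexahydronaphthalen-2(1H)-one, via potassium dienolate 21 (not isolated)
Conditions: t-BuOK (1.1 equiv), t-BuOH/THF, rt; then BnOCH2Cl, −20 to 0 °C
Reagents that add atoms: benzyl chloromethyl ether, ClCOCc1ccccc1
Why: Deconjugative α-alkylation of the thermodynamic heteroannular dienolate (O–C3=C4–C5=C6): C-alkylation at C4 moves the double bond to C5=C6, and the electrophile should enter axially on the α face (the face of the axial H-10, leading directly to the ring A chair, with no angular substituent to block it), which places the CH2OBn group cis to H-10 and sets C4.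

Step 12
Reactants: 22 (1R,4aS,5R,6S)-1-[(benzyloxy)methyl]-5-{(3R)-5-[(tert-butyldimethylsilyl)oxy]-3-methylpentyl}-1,5,6-trimethyl-3,4,4a,5,6,7-hexahydronaphthalen-2(1H)-one
Product: 24 (3R)-5-{(1R,2S,5R,8aS)-5-[(benzyloxy)methyl]-1,2,5-trimethyl-6-oxo-1,2,3,5,6,7,8,8a-octahydronaphthalen-1-yl}-3-methylpentanoic acid, via primary alcohol 23 (not isolated)
Conditions: CrO3, H2SO4, H2O, acetone, 0 °C
Reagents that add atoms: water (second carboxyl oxygen; CrO3 is the oxidant), O
Why: Jones oxidation: the aqueous acid removes the primary silyl ether and the alcohol 23 is oxidised to the carboxylic acid, while the ketone, the benzyl ether and the hindered trisubstituted alkene should be inert at 0 °C.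

Step 13
Reactants: 24 (3R)-5-{(1R,2S,5R,8aS)-5-[(benzyloxy)methyl]-1,2,5-trimethyl-6-oxo-1,2,3,5,6,7,8,8a-octahydronaphthalen-1-yl}-3-methylpentanoic acid
Product: 26 (3R)-5-{(1R,2S,5R,8aS)-5-[(benzyloxy)methyl]-1,2,5-trimethyl-1,2,3,5,6,7,8,8a-octahydronaphthalen-1-yl}-3-methylpentanoic acid, via hydrazone 25 (not isolated)
Conditions: N2H4·H2O, KOH, diethylene glycol, 130 °C then 200 °C; aq. HCl work-up
Reagents that add atoms: none
Why: Wolff–Kishner reduction (Huang-Minlon variant): since C4 is quaternary the C5=C6 bond cannot move into conjugation, and no epimerisable stereocenter lies α to the hydrazone or to the carboxylate.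

Step 14
Reactants: 26 (3R)-5-{(1R,2S,5R,8aS)-5-[(benzyloxy)methyl]-1,2,5-trimethyl-1,2,3,5,6,7,8,8a-octahydronaphthalen-1-yl}-3-methylpentanoic acid
Product: 27 (3R)-5-[(1R,2S,5R,8aS)-5-(hydroxymethyl)-1,2,5-trimethyl-1,2,3,5,6,7,8,8a-octahydronaphthalen-1-yl]-3-methylpentanoic acid
Conditions: Li, NH3(l), THF, −78 °C; NH4Cl
Reagents that add atoms: none
Why: Dissolving-metal cleavage of the benzyl ether (benzylic C–O reduction), in which the isolated trisubstituted alkene and the lithium carboxylate are not reduced.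

Step 15
Reactants: 27 (3R)-5-[(1R,2S,5R,8aS)-5-(hydroxymethyl)-1,2,5-trimethyl-1,2,3,5,6,7,8,8a-octahydronaphthalen-1-yl]-3-methylpentanoic acid
Product: 29 (3R)-5-[(1R,2S,5R,8aS)-5-(acetoxymethyl)-1,2,5-trimethyl-1,2,3,5,6,7,8,8a-octahydronaphthalen-1-yl]-3-methylpentanoic acid, via mixed anhydride 28 (not isolated)
Conditions: Ac2O, pyridine, DMAP (cat.), CH2Cl2, rt; then NaHCO3, H2O/THF, rt; acidify to pH 3
Reagents that add atoms: acetic anhydride, CC(=O)OC(C)=O
Why: DMAP-catalysed acetylation of the neopentyl primary alcohol; the carboxyl group is converted in passing into the mixed anhydride 28, which is hydrolysed far faster than the acetate ester in the bicarbonate work-up.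

Compound list

1 | propanal | CCC=O | starting material
2 | but-3-en-2-one (methyl vinyl ketone) | CC(=O)C=C | starting material
3 | (2S)-2-methyl-5-oxohexanal | O=C[C@@H](C)CCC(C)=O | intermediate
4 | (4S)-4-methylcyclohex-2-en-1-one | O=C1C=C[C@@H](C)CC1 | intermediate
5 | trimethyl{[(3R,4S)-3,4-dimethylcyclohex-1-en-1-yl]oxy}silane (trans) | C[Si](C)(C)OC1=C[C@H](C)[C@@H](C)CC1 | intermediate
6 | (4S)-3,4-dimethylcyclohex-2-en-1-one | O=C1C=C(C)[C@@H](C)CC1 | intermediate
7 | (R)-citronellol, (3R)-3,7-dimethyloct-6-en-1-ol | OCC[C@H](C)CCC=C(C)C | starting material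
8 | tert-butyl{[(3R)-3,7-dimethyloct-6-en-1-yl]oxy}dimethylsilane | CC(C)=CCC[C@@H](C)CCO[Si](C)(C)C(C)(C)C | intermediate
9 | (4R)-6-[(tert-butyldimethylsilyl)oxy]-4-methylhexanoic acid | OC(=O)CC[C@@H](C)CCO[Si](C)(C)C(C)(C)C | intermediate
10 | tert-butyl{[(3S)-5-iodo-3-methylpentyl]oxy}dimethylsilane | ICC[C@@H](C)CCO[Si](C)(C)C(C)(C)C | intermediate
11 | {(3S)-5-[(tert-butyldimethylsilyl)oxy]-3-methylpentyl}magnesium iodide | I[Mg]CC[C@@H](C)CCO[Si](C)(C)C(C)(C)C | intermediate (not isolated)
12 | tert-butyl{[(3R)-5-{(1R,6S)-1,6-dimethyl-3-[(trimethylsilyl)oxy]cyclohex-2-en-1-yl}-3-methylpentyl]oxy}dimethylsilane | C[Si](C)(C)OC1=C[C@](C)(CC[C@@H](C)CCO[Si](C)(C)C(C)(C)C)[C@@H](C)CC1 | intermediate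
13 | (1-bromoethenyl)trimethylsilane | C=C(Br)[Si](C)(C)C | starting material
14 | N-methoxy-N-methylpropanamide | CCC(=O)N(C)OC | starting material
15 | [1-(trimethylsilyl)ethenyl]magnesium bromide | C=C([Mg]Br)[Si](C)(C)C | intermediate (not isolated)
16 | 2-(trimethylsilyl)pent-1-en-3-one | CCC(=O)C(=C)[Si](C)(C)C | intermediate
17 | lithium (3R,4S)-3-{(3R)-5-[(tert-butyldimethylsilyl)oxy]-3-methylpentyl}-3,4-dimethylcyclohex-1-en-1-olate | [Li+].[O-]C1=C[C@](C)(CC[C@@H](C)CCO[Si](C)(C)C(C)(C)C)[C@@H](C)CC1 | intermediate (not isolated)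
18 | (2S,3R,4S)-3-{(3R)-5-[(tert-butyldimethylsilyl)oxy]-3-methylpentyl}-3,4-dimethyl-2-[3-oxo-2-(trimethylsilyl)pentyl]cyclohexan-1-one (both epimers at the silyl-bearing carbon; C2 of the ring drawn as after equilibration) | CCC(=O)C(C[C@@H]1C(=O)CC[C@H](C)[C@@]1(C)CC[C@@H](C)CCO[Si](C)(C)C(C)(C)C)[Si](C)(C)C | intermediate (not isolated)
19 | (2S,3R,4S)-3-{(3R)-5-[(tert-butyldimethylsilyl)oxy]-3-methylpentyl}-3,4-dimethyl-2-(3-oxopentyl)cyclohexan-1-one | CCC(=O)CC[C@@H]1C(=O)CC[C@H](C)[C@@]1(C)CC[C@@H](C)CCO[Si](C)(C)C(C)(C)C | intermediate (not isolated)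
20 | (4aS,5R,6S)-5-{(3R)-5-[(tert-butyldimethylsilyl)oxy]-3-methylpentyl}-1,5,6-trimethyl-4,4a,5,6,7,8-hexahydronaphthalen-2(3H)-one | O=C1CC[C@@H]2C(=C1C)CC[C@H](C)[C@@]2(C)CC[C@@H](C)CCO[Si](C)(C)C(C)(C)C | intermediate
21 | potassium dienolate of 20 (O–C3=C4–C5=C6 in halimane numbering) | [K+].[O-]C1=C(C)C2=CC[C@H](C)[C@@](C)(CC[C@@H](C)CCO[Si](C)(C)C(C)(C)C)[C@@H]2CC1 | intermediate (not isolated)
22 | (1R,4aS,5R,6S)-1-[(benzyloxy)methyl]-5-{(3R)-5-[(tert-butyldimethylsilyl)oxy]-3-methylpentyl}-1,5,6-trimethyl-3,4,4a,5,6,7-hexahydronaphthalen-2(1H)-one | c1ccccc1COC[C@]1(C)C(=O)CC[C@@H]2C1=CC[C@H](C)[C@@]2(C)CC[C@@H](C)CCO[Si](C)(C)C(C)(C)C | intermediate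
23 | (1R,4aS,5R,6S)-1-[(benzyloxy)methyl]-5-[(3R)-5-hydroxy-3-methylpentyl]-1,5,6-trimethyl-3,4,4a,5,6,7-hexahydronaphthalen-2(1H)-one | c1ccccc1COC[C@]1(C)C(=O)CC[C@@H]2C1=CC[C@H](C)[C@@]2(C)CC[C@@H](C)CCO | intermediate (not isolated)
24 | (3R)-5-{(1R,2S,5R,8aS)-5-[(benzyloxy)methyl]-1,2,5-trimethyl-6-oxo-1,2,3,5,6,7,8,8a-octahydronaphthalen-1-yl}-3-methylpentanoic acid | c1ccccc1COC[C@]1(C)C(=O)CC[C@@H]2C1=CC[C@H](C)[C@@]2(C)CC[C@@H](C)CC(=O)O | intermediate
25 | hydrazone of 24 (C=N–NH2 in place of the ring C=O, configuration otherwise unchanged) | c1ccccc1COC[C@]1(C)C(=NN)CC[C@@H]2C1=CC[C@H](C)[C@@]2(C)CC[C@@H](C)CC(=O)O | intermediate (not isolated)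
26 | (3R)-5-{(1R,2S,5R,8aS)-5-[(benzyloxy)methyl]-1,2,5-trimethyl-1,2,3,5,6,7,8,8a-octahydronaphthalen-1-yl}-3-methylpentanoic acid | c1ccccc1COC[C@]1(C)CCC[C@@H]2C1=CC[C@H](C)[C@@]2(C)CC[C@@H](C)CC(=O)O | intermediate
27 | (3R)-5-[(1R,2S,5R,8aS)-5-(hydroxymethyl)-1,2,5-trimethyl-1,2,3,5,6,7,8,8a-octahydronaphthalen-1-yl]-3-methylpentanoic acid | OC[C@]1(C)CCC[C@@H]2C1=CC[C@H](C)[C@@]2(C)CC[C@@H](C)CC(=O)O | intermediate
28 | mixed acetic anhydride of 29 (carboxyl group as C(=O)–O–C(=O)CH3) | CC(=O)OC[C@]1(C)CCC[C@@H]2C1=CC[C@H](C)[C@@]2(C)CC[C@@H](C)CC(=O)OC(C)=O | intermediate (not isolated)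
29 | (3R)-5-[(1R,2S,5R,8aS)-5-(acetoxymethyl)-1,2,5-trimethyl-1,2,3,5,6,7,8,8a-octahydronaphthalen-1-yl]-3-methylpentanoic acid (CNP0148247.1) | CC(=O)OC[C@]1(C)CCC[C@@H]2C1=CC[C@H](C)[C@@]2(C)CC[C@@H](C)CC(=O)O | target

Total step count: 15. Longest linear sequence: 11 steps (steps 1, 2, 3, 4, 8, 10, 11, 12, 13, 14, 15).

The three steps most likely to fail

Step 11. The ambident dienolate 21 may be alkylated on oxygen by the hard chloromethyl ether, or carbon attack may occur partly on the β face and erode the C4 configuration. The fallback sets out from 20 and comes back at 22. The same dienolate 21 is trapped at −78 °C with gaseous monomeric formaldehyde (an aldol addition in place of the SN2 alkylation, quenched cold with AcOH) to give the hydroxymethyl ketone F1. Its neopentyl alcohol is then benzylated under acidic conditions with benzyl 2,2,2-trichloroacetimidate and catalytic TfOH, base being avoided to prevent retro-aldol loss of formaldehyde.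

Step 10. Michael addition at the neopentyl enolate carbon C10 may be slow, so that proton transfer and anionic oligomerisation consume 16, and the aldol stage may stall at a bridged ketol. The fallback sets out from 12 and comes back at 20. A Mukaiyama–Michael addition of 12 to commercial pent-1-en-3-one under TiCl4/Ti(Oi-Pr)4 in CH2Cl2 at −78 °C (activation of the acceptor instead of an enolate anion) should give the diketone 19, now isolated after aqueous work-up. A separate treatment with KOH in MeOH then closes ring A; no new compound is involved.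

Step 13. Hydrazone formation at the C3 ketone, flanked by the quaternary C4, may be incomplete, and prolonged heating in strong base invites azine formation and decomposition. The fallback sets out from 24 and comes back at 26. The ketone is converted into its only possible enol triflate F2 (KN(SiMe3)2, 2.2 equiv, PhNTf2, THF, −78 °C; enolisation is possible only toward C2). The triflate is reduced with Pd(OAc)2/PPh3, Bu3N and HCO2H to the 2,5-diene acid F3. The cis-disubstituted C2=C3 bond is then saturated with diimide (potassium azodicarboxylate, AcOH), which should spare the hindered trisubstituted C5=C6 bond.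

Further compounds

F1 | step 11 | (1R,4aS,5R,6S)-5-{(3R)-5-[(tert-butyldimethylsilyl)oxy]-3-methylpentyl}-1-(hydroxymethyl)-1,5,6-trimethyl-3,4,4a,5,6,7-hexahydronaphthalen-2(1H)-one | OC[C@]1(C)C(=O)CC[C@@H]2C1=CC[C@H](C)[C@@]2(C)CC[C@@H](C)CCO[Si](C)(C)C(C)(C)C
F0 | step 10 | none | none
F2 | step 13 | (3R)-5-{(1R,2S,5R,8aS)-5-[(benzyloxy)methyl]-1,2,5-trimethyl-6-[(trifluoromethanesulfonyl)oxy]-1,2,3,5,8,8a-hexahydronaphthalen-1-yl}-3-methylpentanoic acid | c1ccccc1COC[C@]1(C)C(OS(=O)(=O)C(F)(F)F)=CC[C@@H]2C1=CC[C@H](C)[C@@]2(C)CC[C@@H](C)CC(=O)O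
F3 | step 13 | (3R)-5-{(1R,2S,5R,8aS)-5-[(benzyloxy)methyl]-1,2,5-trimethyl-1,2,3,5,8,8a-hexahydronaphthalen-1-yl}-3-methylpentanoic acid | c1ccccc1COC[C@]1(C)C=CC[C@@H]2C1=CC[C@H](C)[C@@]2(C)CC[C@@H](C)CC(=O)O
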